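3 questions stood open on two flasks of equal charge, Monday's cold and Sunday's warm.

| flask | Q | J | temperature | remark | time |
|---|---|---|---|---|---|
| green | 0.69 M | 0.51 M | −15 °C | run made earlier |  |
| grey | 0.69 M | 1.1 M | −4 °C | run made earlier |  |
| red | 1.4 M | 0.759 M | −15 °C | run made earlier |  |
| Monday's | 0.69 M | 0.759 M | −20 °C |  | 40 h |
| Sunday's | 0.69 M | 0.759 M | 0 °C |  | 40 h |

- green (time / h: Z / %, G / %): 2.50: 70.9, 0; 4.00: 85.9, 0; 6.00: 93.6, 1.9; 10.0: 94.3, 2.1; 15.0: 92.3, 4.1; 20.0: 91.1, 8.1; 30.0: 85.2, 13.6
- grey (time / h: Z / %, G / %): 0.667: 74.0, 1.3; 2.50: 93.5, 8.1; 5.00: 81.7, 19.2; 6.00: 76.6, 25.3; 10.0: 57.9, 40.2; 12.0: 51.1, 49.6; 15.0: 42.0, 60.2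
- red (time / h: Z / %, G / %): 6.00: 93.7, 1.6; 12.0: 95.1, 5.0; 20.0: 91.1, 7.9; 25.0: 88.4, 10.4; 30.0: 88.2, 12.6

(each reading ± 1 percentage point)

* the flask that comes out highest in amount of Z, in percent of the Q charged, or "all alike" when all lie within 1.5 percentage points (Monday's / Sunday's / all alike)
* Z at the end, in percent of the Q charged, Monday's
* Z at the end, in percent of the Q charged, Sunday's

- a reading or a percentage of G counts all its forms, free or not

In the green run Q had become Z within hours, reading 94.3% Z at 10.0 h, so I asked how fast G then took Z. The grey run was the telling one: from 5.00 h to 15.0 h Z fell to half, yet G's hourly gain over the last stretch was 90.1% of that over the early one. So I tied the rate to J. I defined κ as G made per hour per unit of J charged, which read 0.00613 h⁻¹ in green, 0.00775 h⁻¹ in red and 0.0252 h⁻¹ in grey. A straight line in ln κ against temperature through green and grey gave 0.00323 h⁻¹ for Monday's and 0.0421 h⁻¹ for Sunday's.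

I carried the feed time τ, the charged Q divided by κ times the charged J, which is the time G needs to equal the charged Q at the rate κ gives: 21.6 h on Sunday and 282 h on Monday. One extreme holds the rate constant (zero order in Z), so Z falls on a straight line: 85.8% on Monday, and none on Sunday, since 40 h exceeds τ. The other makes the rate proportional to Z, so Z is e^(−t/τ) at time t: 86.8% and 15.7%. I expected the real flask between them, since in the grey run G kept more of its rate than Z kept of its amount, but that was an estimate and no bound: neither extreme holds the slow start of the green run, where G still read 0% at 4.00 h. I committed to Monday's at about 86.8% and Sunday's midway, 7.85%, so Monday's highest.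

The forecast gave Monday's highest, with 93% and 1%, holding that “Z then decays first order”.

    Q → Z (k = 3.30 h⁻¹, Ea = 74.0 kJ mol⁻¹)
    J → X (k = 0.0980 h⁻¹, Ea = 82.0 kJ mol⁻¹)
    Z + X → G (k = 0.710 M⁻¹ h⁻¹, Ea = 67.0 kJ mol⁻¹)
    2 X → E (k = 0.170 M⁻¹ h⁻¹, Ea = 77.0 kJ mol⁻¹)
    L ⇌ G, rate k5*(cs5 - [G]) while solid is left; crystals form when [G] > cs5 (solubility = 0.250 M, k = 16.0 h⁻¹)
    G → D (k = 1.80 × 10⁻⁴ h⁻¹, Ea = 103 kJ mol⁻¹)
    (constants at 0 °C)

Monday's came out highest, at 88.1% against Sunday's 11.2%. Sunday's lay between my two extremes, but Monday's did not: it stood 1.3 percentage points above the higher one. The same flask at −5 °C has a feed time of 41.1 h, close to its 40 h, which gives the two extremes as 2.58% and 37.8%. That flask gave Z 24.1%.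

The earlier runs and the new flask are simulated with made-up constants; scatter was added.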